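**Retrosynthetic overview**
1. The C3 stereocenter (alpha to the C4 ketone and benzylic, hence labile) is set late: racemic protected isoflavanone 20 → cis-(3S,4S)-alcohol by dynamic kinetic transfer hydrogenation → reoxidation → MOM removal.
2. The C6 prenyl group comes from a C6 aryl triflate (Stille coupling); the two oxygens of a 6,7-diol are told apart because O7 is para to the C4 carbonyl.
3. Ring C is the only ring made: one operation joins a mirror-symmetric 4,5-bis(benzyloxy)benzyne (ring A) to 2-arylacrylic acid 13 (ring B plus C2, C3, C4 and O1). It forms O1–C8a and C4–C4a by insertion of the aryne into the acid C–O bond, then O1–C2 by oxa-Michael closure.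
4. Enabling feature: on ring A the ether oxygen O1 (on C8a) and the ketone carbon C4 (on C4a) sit on adjacent carbons, and C2 is an unsubstituted methylene beta to C4, so ring C is an ortho-acylphenol added to its own 2-aryl enone. C5 and C8 carry hydrogen, so the ring A partner can be a symmetric aryne.
5. Rings A and B are carried in from phenols 1 and 7.

Key step: step 9

Remark: the (S,S)-TsDPEN ruthenium catalyst is assumed to reduce 20 with the facial sense known for 1-tetralone and chroman-4-one (S carbinol), which with the cis preference of the dynamic kinetic resolution leads to 3S; the (R,R) catalyst would be used if the sense proved opposite.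

**Route**

Step 1
Reactants: 1 3,4-bis(benzyloxy)phenol
Product: 2 2-bromo-4,5-bis(benzyloxy)phenol
Conditions: NBS, MeCN, 0 °C
Reagents that add atoms: N-bromosuccinimide, O=C1CCC(=O)N1Br
Why: Electrophilic aromatic bromination goes ortho to the free hydroxyl and para to the 3-benzyloxy group, the least hindered activated position.

Step 2
Reactants: 2 2-bromo-4,5-bis(benzyloxy)phenol
Product: 3 [2-bromo-4,5-bis(benzyloxy)phenoxy]trimethylsilane
Conditions: HMDS, THF, reflux
Reagents that add atoms: hexamethyldisilazane, C[Si](C)(C)N[Si](C)(C)C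
Why: O-silylation of the phenol with HMDS gives the silyl ether needed for the retro-Brook transfer without forming any salt.

Step 3
Reactants: 3 [2-bromo-4,5-bis(benzyloxy)phenoxy]trimethylsilane
Product: 6 4,5-bis(benzyloxy)-2-(trimethylsilyl)phenyl trifluoromethanesulfonate, via aryllithium 4 (not isolated), via lithium 2-silylphenoxide 5 (not isolated)
Conditions: n-BuLi, THF, −78 °C; then Tf2O, −78 °C to rt
Reagents that add atoms: trifluoromethanesulfonic anhydride, O=S(=O)(OS(=O)(=O)C(F)(F)F)C(F)(F)F
Why: Bromine–lithium exchange followed by retro-Brook (oxygen-to-carbon) silyl migration gives phenoxide 5, which Tf2O traps on oxygen, the standard entry to ortho-silylaryl triflate aryne precursors.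

Step 4
Reactants: 7 2,5-dimethoxyphenol
Product: 8 4-bromo-2,5-dimethoxyphenol
Conditions: NBS, MeCN, 0 °C
Reagents that add atoms: N-bromosuccinimide, O=C1CCC(=O)N1Br
Why: Electrophilic bromination goes para to the hydroxyl and ortho to the 5-methoxy group, the doubly activated position.

Step 5
Reactants: 8 4-bromo-2,5-dimethoxyphenol
Product: 9 1-bromo-2,5-dimethoxy-4-(methoxymethoxy)benzene
Conditions: MOMCl, i-Pr2NEt, CH2Cl2, 0 °C to rt
Reagents that add atoms: chloromethyl methyl ether, COCCl
Why: Williamson-type O-alkylation gives the MOM acetal, which tolerates organolithium, base, fluoride and hydrogenolysis in the steps ahead.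

Step 6
Reactants: 9 1-bromo-2,5-dimethoxy-4-(methoxymethoxy)benzene
Product: 11 ethyl 2-[2,5-dimethoxy-4-(methoxymethoxy)phenyl]-2-oxoacetate, via aryllithium 10 (not isolated)
Conditions: n-BuLi, THF, −78 °C; then inverse addition to diethyl oxalate (3 equiv), THF, −78 °C
Reagents that add atoms: diethyl oxalate, CCOC(=O)C(=O)OCC
Why: Bromine–lithium exchange and acylation of the aryllithium by excess oxalate at low temperature stops at the alpha-keto ester.

Step 7
Reactants: 11 ethyl 2-[2,5-dimethoxy-4-(methoxymethoxy)phenyl]-2-oxoacetate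
Product: 12 ethyl 2-[2,5-dimethoxy-4-(methoxymethoxy)phenyl]acrylate
Conditions: Ph3PCH3Br, KOtBu, THF, 0 °C to rt
Reagents that add atoms: methyltriphenylphosphonium bromide, C[P+](c1ccccc1)(c1ccccc1)c1ccccc1.[Br-]
Why: Wittig methylenation takes place at the ketone carbonyl of the alpha-keto ester, the more electrophilic of the two, and gives the 2-arylacrylate.

Step 8
Reactants: 12 ethyl 2-[2,5-dimethoxy-4-(methoxymethoxy)phenyl]acrylate
Product: 13 2-[2,5-dimethoxy-4-(methoxymethoxy)phenyl]acrylic acid
Conditions: LiOH, THF/H2O, rt; then 1 M HCl to pH 3, 0 °C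
Reagents that add atoms: lithium hydroxide, [Li+].[OH-]
Why: Saponification at room temperature, with a brief cold acidification that the MOM acetal tolerates, gives the free acid that the aryne step requires.

Step 9
Reactants: 6 4,5-bis(benzyloxy)-2-(trimethylsilyl)phenyl trifluoromethanesulfonate, 13 2-[2,5-dimethoxy-4-(methoxymethoxy)phenyl]acrylic acid
Product: 16 rac-6,7-bis(benzyloxy)-3-[2,5-dimethoxy-4-(methoxymethoxy)phenyl]chroman-4-one, via benzyne 14 (not isolated), via ortho-acylphenoxide 15 (not isolated)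
Conditions: CsF (4 equiv), THF, 125 °C, sealed tube
Reagents that add atoms: none
Why: Fluoride unmasks benzyne 14 from 6, the cesium carboxylate of 13 adds through oxygen, the aryl carbanion so formed attacks its own ester carbonyl through a four-membered transition state and the adduct opens to ortho-acylphenoxide 15 (net insertion of the aryne into the acid C–O bond, forming O1–C8a and C4–C4a), and the phenoxide then adds to the terminal methylene of its 2-aryl enone. The closest known reaction type is the fluoride-mediated intermolecular C–O addition of carboxylic acids to arynes, which with alpha,beta-unsaturated acids continues to chroman-4-ones. Ring C, the only ring formed, closes by a 6-endo-trig oxa-Michael addition (O1–C2). The new stereocenter C3 arises by unselective protonation of the resulting enolate, so 16 is racemic by design and C3 is set in step 14. The step needs regiocontrol of oxygen versus acyl placement on ring A and chemoselective capture of the aryne by the carboxylate: the first is secured because the 4,5-bis(benzyloxy) pattern makes the two aryne carbons equivalent by mirror symmetry, the second because every phenol is masked and the acid is the only protic nucleophile.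

Step 10
Reactants: 16 rac-6,7-bis(benzyloxy)-3-[2,5-dimethoxy-4-(methoxymethoxy)phenyl]chroman-4-one
Product: 17 rac-6,7-dihydroxy-3-[2,5-dimethoxy-4-(methoxymethoxy)phenyl]chroman-4-one
Conditions: H2 (1 atm), Pd/C, EtOAc/MeOH, rt
Reagents that add atoms: none
Why: Hydrogenolysis of the two benzyl ethers leaves the aryl ketone and the MOM acetal untouched and exposes the catechol before any alkene is present.

Step 11
Reactants: 17 rac-6,7-dihydroxy-3-[2,5-dimethoxy-4-(methoxymethoxy)phenyl]chroman-4-one
Product: 18 rac-6-hydroxy-7-(methoxymethoxy)-3-[2,5-dimethoxy-4-(methoxymethoxy)phenyl]chroman-4-one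
Conditions: MOMCl (1.05 equiv), i-Pr2NEt, CH2Cl2, 0 °C
Reagents that add atoms: chloromethyl methyl ether, COCCl
Why: The 7-hydroxyl is para to the C4 carbonyl and therefore the more acidic phenol, so one equivalent of MOMCl under weak base should alkylate it selectively (site-selective Williamson etherification).

Step 12
Reactants: 18 rac-6-hydroxy-7-(methoxymethoxy)-3-[2,5-dimethoxy-4-(methoxymethoxy)phenyl]chroman-4-one
Product: 19 rac-3-[2,5-dimethoxy-4-(methoxymethoxy)phenyl]-7-(methoxymethoxy)-4-oxochroman-6-yl trifluoromethanesulfonate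
Conditions: Tf2O, pyridine, CH2Cl2, 0 °C
Reagents that add atoms: trifluoromethanesulfonic anhydride, O=S(=O)(OS(=O)(=O)C(F)(F)F)C(F)(F)F
Why: O-sulfonylation of the remaining 6-hydroxyl gives the aryl triflate as the handle for C–C coupling.

Step 13
Reactants: 19 rac-3-[2,5-dimethoxy-4-(methoxymethoxy)phenyl]-7-(methoxymethoxy)-4-oxochroman-6-yl trifluoromethanesulfonate
Product: 20 rac-3-[2,5-dimethoxy-4-(methoxymethoxy)phenyl]-7-(methoxymethoxy)-6-(3-methylbut-2-en-1-yl)chroman-4-one
Conditions: tributyl(prenyl)stannane, Pd(PPh3)4 (5 mol%), LiCl (3 equiv), DMF, 90 °C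
Reagents that add atoms: tributyl(3-methylbut-2-en-1-yl)stannane, CC(C)=CC[Sn](CCCC)(CCCC)CCCC
Why: Stille coupling of the aryl triflate is neutral, tolerates the enolisable ketone and should give the linear prenyl group at C6 by reductive elimination from the less hindered allyl terminus.

Step 14
Reactants: 20 rac-3-[2,5-dimethoxy-4-(methoxymethoxy)phenyl]-7-(methoxymethoxy)-6-(3-methylbut-2-en-1-yl)chroman-4-one
Product: 21 (3S,4S)-3-[2,5-dimethoxy-4-(methoxymethoxy)phenyl]-7-(methoxymethoxy)-6-(3-methylbut-2-en-1-yl)chroman-4-ol (cis)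
Conditions: RuCl[(S,S)-TsDPEN](p-cymene) (2 mol%), HCO2H/Et3N (5:2), EtOAc, 40 °C
Reagents that add atoms: none
Why: Noyori asymmetric transfer hydrogenation with dynamic kinetic resolution: Et3N keeps C3 of 20 equilibrating through the enol while the (S,S) catalyst reduces only the enantiomer in which hydride can enter C4 from its preferred face anti to the C3 aryl group, so C4 (S, catalyst control) and C3 (S, cis to the hydroxyl) are set together.

Step 15
Reactants: 21 (3S,4S)-3-[2,5-dimethoxy-4-(methoxymethoxy)phenyl]-7-(methoxymethoxy)-6-(3-methylbut-2-en-1-yl)chroman-4-ol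
Product: 22 (3S)-3-[2,5-dimethoxy-4-(methoxymethoxy)phenyl]-7-(methoxymethoxy)-6-(3-methylbut-2-en-1-yl)chroman-4-one
Conditions: Dess–Martin periodinane, CH2Cl2, 0 °C to rt
Reagents that add atoms: none
Why: Dess–Martin oxidation returns the C4 ketone under neutral, non-enolising conditions, so the C3 center set in step 14 should be kept.

Step 16
Reactants: 22 (3S)-3-[2,5-dimethoxy-4-(methoxymethoxy)phenyl]-7-(methoxymethoxy)-6-(3-methylbut-2-en-1-yl)chroman-4-one
Product: 23 (3S)-7-hydroxy-3-(4-hydroxy-2,5-dimethoxyphenyl)-6-(3-methylbut-2-en-1-yl)chroman-4-one (CNP0256988.2)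
Conditions: NaHSO4·SiO2, wet CH2Cl2, rt
Reagents that add atoms: none
Why: Mild heterogeneous acid hydrolysis of the two phenolic MOM acetals at room temperature frees both phenols without base and with minimal enolisation at C3 or activation of the prenyl alkene.

**Compound list**
1 | 3,4-bis(benzyloxy)phenol | Oc1ccc(OCc2ccccc2)c(OCc2ccccc2)c1 | starting material
2 | 2-bromo-4,5-bis(benzyloxy)phenol | Oc1cc(OCc2ccccc2)c(OCc2ccccc2)cc1Br | intermediate
3 | [2-bromo-4,5-bis(benzyloxy)phenoxy]trimethylsilane | C[Si](C)(C)Oc1cc(OCc2ccccc2)c(OCc2ccccc2)cc1Br | intermediate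
4 | [4,5-bis(benzyloxy)-2-(trimethylsilyloxy)phenyl]lithium (not isolated) | C[Si](C)(C)Oc1cc(OCc2ccccc2)c(OCc2ccccc2)cc1[Li] | intermediate
5 | lithium 4,5-bis(benzyloxy)-2-(trimethylsilyl)phenoxide (not isolated) | [Li]Oc1cc(OCc2ccccc2)c(OCc2ccccc2)cc1[Si](C)(C)C | intermediate
6 | 4,5-bis(benzyloxy)-2-(trimethylsilyl)phenyl trifluoromethanesulfonate | C[Si](C)(C)c1cc(OCc2ccccc2)c(OCc2ccccc2)cc1OS(=O)(=O)C(F)(F)F | intermediate
7 | 2,5-dimethoxyphenol | COc1ccc(OC)c(O)c1 | starting material
8 | 4-bromo-2,5-dimethoxyphenol | COc1cc(Br)c(OC)cc1O | intermediate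
9 | 1-bromo-2,5-dimethoxy-4-(methoxymethoxy)benzene | COCOc1cc(OC)c(Br)cc1OC | intermediate
10 | [2,5-dimethoxy-4-(methoxymethoxy)phenyl]lithium (not isolated) | [Li]c1cc(OC)c(OCOC)cc1OC | intermediate
11 | ethyl 2-[2,5-dimethoxy-4-(methoxymethoxy)phenyl]-2-oxoacetate | CCOC(=O)C(=O)c1cc(OC)c(OCOC)cc1OC | intermediate
12 | ethyl 2-[2,5-dimethoxy-4-(methoxymethoxy)phenyl]acrylate | CCOC(=O)C(=C)c1cc(OC)c(OCOC)cc1OC | intermediate
13 | 2-[2,5-dimethoxy-4-(methoxymethoxy)phenyl]acrylic acid | OC(=O)C(=C)c1cc(OC)c(OCOC)cc1OC | intermediate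
14 | 4,5-bis(benzyloxy)benzyne (not isolated) | C1(OCc2ccccc2)=CC#CC=C1OCc1ccccc1 | intermediate
15 | 1-[4,5-bis(benzyloxy)-2-hydroxyphenyl]-2-[2,5-dimethoxy-4-(methoxymethoxy)phenyl]prop-2-en-1-one, present as its cesium phenoxide (not isolated) | C=C(C(=O)c1cc(OCc2ccccc2)c(OCc2ccccc2)cc1O)c1cc(OC)c(OCOC)cc1OC | intermediate
16 | rac-6,7-bis(benzyloxy)-3-[2,5-dimethoxy-4-(methoxymethoxy)phenyl]chroman-4-one | COc1cc(C2COc3cc(OCc4ccccc4)c(OCc4ccccc4)cc3C2=O)c(OC)cc1OCOC | intermediate
17 | rac-6,7-dihydroxy-3-[2,5-dimethoxy-4-(methoxymethoxy)phenyl]chroman-4-one | COc1cc(C2COc3cc(O)c(O)cc3C2=O)c(OC)cc1OCOC | intermediate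
18 | rac-6-hydroxy-7-(methoxymethoxy)-3-[2,5-dimethoxy-4-(methoxymethoxy)phenyl]chroman-4-one | COc1cc(C2COc3cc(OCOC)c(O)cc3C2=O)c(OC)cc1OCOC | intermediate
19 | rac-3-[2,5-dimethoxy-4-(methoxymethoxy)phenyl]-7-(methoxymethoxy)-4-oxochroman-6-yl trifluoromethanesulfonate | COc1cc(C2COc3cc(OCOC)c(OS(=O)(=O)C(F)(F)F)cc3C2=O)c(OC)cc1OCOC | intermediate
20 | rac-3-[2,5-dimethoxy-4-(methoxymethoxy)phenyl]-7-(methoxymethoxy)-6-(3-methylbut-2-en-1-yl)chroman-4-one | COc1cc(C2COc3cc(OCOC)c(CC=C(C)C)cc3C2=O)c(OC)cc1OCOC | intermediate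
21 | (3S,4S)-3-[2,5-dimethoxy-4-(methoxymethoxy)phenyl]-7-(methoxymethoxy)-6-(3-methylbut-2-en-1-yl)chroman-4-ol (cis) | COc1cc([C@H]2COc3cc(OCOC)c(CC=C(C)C)cc3[C@H]2O)c(OC)cc1OCOC | intermediate
22 | (3S)-3-[2,5-dimethoxy-4-(methoxymethoxy)phenyl]-7-(methoxymethoxy)-6-(3-methylbut-2-en-1-yl)chroman-4-one | COc1cc([C@H]2COc3cc(OCOC)c(CC=C(C)C)cc3C2=O)c(OC)cc1OCOC | intermediate
23 | (3S)-7-hydroxy-3-(4-hydroxy-2,5-dimethoxyphenyl)-6-(3-methylbut-2-en-1-yl)chroman-4-one | COc1cc([C@H]2COc3cc(O)c(CC=C(C)C)cc3C2=O)c(OC)cc1O | target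

**Step count**
Total steps: 16. Longest linear sequence: 13 (steps 4 to 16); the ring A branch (steps 1 to 3) joins at step 9.

**Steps most likely to fail, with fallbacks**

Step 9. At 125 °C the 2-arylacrylate may oligomerise before it meets the aryne, the aryl carbanion may be diverted into conjugate addition at the unsubstituted methylene instead of the acyl shift, and the product enolate may be arylated by excess aryne. The fallback builds ring C in two stages from a saturated acid. Keto ester 11 is saponified and reduced in one pot under Wolff–Kishner conditions (KOH, N2H4·H2O, diethylene glycol, 130 to 190 °C) to 2-[2,5-dimethoxy-4-(methoxymethoxy)phenyl]acetic acid F1. This acid, which cannot polymerise or undergo conjugate addition, is combined with 6 under the same CsF conditions and should give, by the same aryne C–O insertion, 1-[4,5-bis(benzyloxy)-2-hydroxyphenyl]-2-[2,5-dimethoxy-4-(methoxymethoxy)phenyl]ethan-1-one F2. Alpha-methylenation of F2 with paraformaldehyde and Et2NH in refluxing EtOH (Mannich condensation, elimination, oxa-Michael closure) returns to 16.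

Step 13. Allyl transposition during transmetalation may give the branched 1,1-dimethylallyl isomer, and oxidative addition of the electron-rich triflate may be slow enough for triflate hydrolysis to compete. The fallback sets out from 19: Stille coupling with allyltributylstannane (Pd(PPh3)4, LiCl, DMF, 90 °C), which has no regiochemical ambiguity, should give rac-6-allyl-3-[2,5-dimethoxy-4-(methoxymethoxy)phenyl]-7-(methoxymethoxy)chroman-4-one F3. Cross-metathesis of F3 with excess 2-methyl-2-butene (second-generation Grubbs catalyst, CH2Cl2, 40 °C) converts the allyl into the prenyl group and rejoins the route at 20.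

Step 16. Acid may promote enolisation, eroding the C3 configuration, and cyclisation of the freed 7-hydroxyl onto the prenyl alkene. The fallback moves the acid step to the racemic stage and carries fluoride-labile silyl ethers through the stereo-defining steps. From 20, both MOM groups are removed (HCl, MeOH, rt) to give rac-7-hydroxy-3-(4-hydroxy-2,5-dimethoxyphenyl)-6-(3-methylbut-2-en-1-yl)chroman-4-one F4. Silylation (TBSCl, imidazole, DMF) gives the racemic bis(tert-butyldimethylsilyl) ether F5. The transfer hydrogenation of step 14 then gives the cis-(3S,4S) bis-silyl alcohol F6, and Dess–Martin oxidation gives the (3S) bis-silyl ketone F7. Buffered HF·pyridine in THF at 0 °C, a non-enolising desilylation, arrives at 23.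

**Further compounds**
F1 | step 9 | 2-[2,5-dimethoxy-4-(methoxymethoxy)phenyl]acetic acid | OC(=O)Cc1cc(OC)c(OCOC)cc1OC
F2 | step 9 | 1-[4,5-bis(benzyloxy)-2-hydroxyphenyl]-2-[2,5-dimethoxy-4-(methoxymethoxy)phenyl]ethan-1-one | O=C(Cc1cc(OC)c(OCOC)cc1OC)c1cc(OCc2ccccc2)c(OCc2ccccc2)cc1O
F3 | step 13 | rac-6-allyl-3-[2,5-dimethoxy-4-(methoxymethoxy)phenyl]-7-(methoxymethoxy)chroman-4-one | COc1cc(C2COc3cc(OCOC)c(CC=C)cc3C2=O)c(OC)cc1OCOC
F4 | step 16 | rac-7-hydroxy-3-(4-hydroxy-2,5-dimethoxyphenyl)-6-(3-methylbut-2-en-1-yl)chroman-4-one | COc1cc(C2COc3cc(O)c(CC=C(C)C)cc3C2=O)c(OC)cc1O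
F5 | step 16 | rac-7-(tert-butyldimethylsilyloxy)-3-[4-(tert-butyldimethylsilyloxy)-2,5-dimethoxyphenyl]-6-(3-methylbut-2-en-1-yl)chroman-4-one | COc1cc(C2COc3cc(O[Si](C)(C)C(C)(C)C)c(CC=C(C)C)cc3C2=O)c(OC)cc1O[Si](C)(C)C(C)(C)C
F6 | step 16 | (3S,4S)-7-(tert-butyldimethylsilyloxy)-3-[4-(tert-butyldimethylsilyloxy)-2,5-dimethoxyphenyl]-6-(3-methylbut-2-en-1-yl)chroman-4-ol | COc1cc([C@H]2COc3cc(O[Si](C)(C)C(C)(C)C)c(CC=C(C)C)cc3[C@H]2O)c(OC)cc1O[Si](C)(C)C(C)(C)C
F7 | step 16 | (3S)-7-(tert-butyldimethylsilyloxy)-3-[4-(tert-butyldimethylsilyloxy)-2,5-dimethoxyphenyl]-6-(3-methylbut-2-en-1-yl)chroman-4-one | COc1cc([C@H]2COc3cc(O[Si](C)(C)C(C)(C)C)c(CC=C(C)C)cc3C2=O)c(OC)cc1O[Si](C)(C)C(C)(C)C
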